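The data come from a simulation for an exercise, noise included.

The dawn run keeps 47% of its starting material at 12.0 h, and the noon run keeps 50% at 12.0 h, with more of both charges in the noon flask .

| flask | starting material | free catalyst | remark | time |
|---|---|---|---|---|
| dawn | 0.99 M | 12 mM | run made earlier |  |
| noon | 2.3 M | 18 mM | run made earlier |  |
| violet | 0.80 M | 12 mM |  | 12 h |
| red | 0.80 M | 4.0 mM |  | 12 h |
| amber | 1.2 M | 50 mM |  | 12 h |
| teal | 2.3 M | 8.0 mM |  | 12 h |
| grey | 2.3 M | 12 mM |  | 12 h |

| run | time / h | product / % | starting material / % |
|---|---|---|---|
| dawn | 1.00 | 8 | 93 |
| dawn | 1.50 | 9 | 87 |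
| dawn | 2.50 | 16 | 85 |
| dawn | 4.00 | 21 | 72 |
| dawn | 8.00 | 40 | 59 |
| dawn | 12.0 | 50 | 47 |
| noon | 2.50 | 17 | 82 |
| noon | 5.00 | 32 | 70 |
| noon | 8.00 | 41 | 59 |
| noon | 10.0 | 46 | 54 |
| noon | 12.0 | 51 | 50 |

(standard deviation of a reading: 1.5 percentage points)

- amounts and yields of product count idle complex too
- reactions considered so far: starting material + free catalyst -> catalyst intermediate A; catalyst intermediate A -> catalyst intermediate B; catalyst intermediate B <-> free catalyst + product; free catalyst + product <-> idle complex

* all flasks from highest to lowest amount of product, in percent of the starting material charged, at 12 h (violet / red / amber / teal / grey)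
* the amount of product, in percent of the starting material charged of the flask you put first, at 12 h
* the amount of product, in percent of the starting material charged of the flask you put last, at 12 h

I treat each flask as pseudo-first-order in starting material and call the free catalyst charged, multiplied by the hours that halve the starting material, the halving dose. The dawn run gives 132 mM·h, and the noon run gives 216 mM·h, so the dose reads larger in the noon run.

I assume the dose follows the charge of starting material, and a straight line through these two doses gives 120 mM·h for violet and red and 146 mM·h for amber, while grey and teal take the noon dose, having the noon charge of starting material. Catalyst times hours, divided by the dose, counts the halvings in each flask, and I take product as starting material used. My reckoning is amber 94.2%, violet 56.5%, grey 37.0%, teal 26.5% and red 24.2%. Teal and red lie 2.3 percentage points apart, against a scatter of 1.5 points, and amber goes further than either run has been read.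

The forecast gives my order, amber > violet > grey > teal > red, with amber at 90%, lower than mine, and red at 24%, on the ground that “the catalyst is partly saturated at high starting material”.

The flasks stand amber > violet > grey > teal > red, with amber at 88.3% and red at 25.4%.

    starting material + free catalyst → catalyst intermediate A (k = 0.00227 L mol⁻¹ s⁻¹)
    catalyst intermediate A → catalyst intermediate B (k = 0.00920 s⁻¹)
    catalyst intermediate B ⇌ free catalyst + product (K = 1.20 M, k = 0.248 s⁻¹)
    free catalyst + product ⇌ idle complex (K = 0.676 L mol⁻¹, k = 4.38 × 10⁻⁴ L mol⁻¹ s⁻¹)

Amber ends lower than my reckoning, and red ends higher. From the dawn flask's 51.7% at 12.0 h, without the scatter, amber's catalyst charge by itself gives 90.0%, and amber's starting material by itself gives 49.5%. For a neighbour of red with 16.0 mM of free catalyst, the dose line gives 1.60 halvings, so 33.0% of the starting material should remain, and that flask holds 36.5% at 12.0 h.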